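**Retrosynthetic overview**
- The tetrahydrofuran is closed last: an aryllithium adds to a γ-lactone to give a cyclic hemiketal, ionic hydrogenation of its oxocarbenium ion sets the C5–H bond, and debenzylation follows.
- That γ-lactone (ring B, carbonyl = future C5) comes from oxidative lactonisation of a 1,2,4-triol whose benzylic carbinol (C2) is set by chelate-controlled reduction of an α-hydroxy aryl ketone.
- The aryl ketone comes from an aryl Grignard reagent and the Weinreb amide made by opening a small α-hydroxy-α,β-dimethyl-γ-butyrolactone (ring A).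
- Ring A comes from the key C3–C4 bond: a catalytic enantioselective syn Mukaiyama aldol between a propionate thioester silyl ketene acetal and a pyruvate ester, which sets both methyl-bearing centres.
- Ring order: butyrolactone ring A (opened again), then butyrolactone ring B, then the tetrahydrofuran.

Assumption and convention: target numbering is O1, C2(Ar), C3(OH)(Me), C4(Me), C5(Ar); the target is (2R,3S,4R,5R), with both aryls and both methyls on one face and OH on the other. The sense of induction of Cu(OTf)2/(S,S)-t-Bu-box is taken as known for pyruvate aldols (si-face attack, (S)-carbinol, syn).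

**Route**

Step 1
Reactants: 1 S-ethyl propanethioate
Product: 3 (Z)-1-(ethylsulfanyl)-1-[(trimethylsilyl)oxy]prop-1-ene, via lithium enolate 2 (not isolated)
Conditions: LiN(iPr)2, THF, −78 °C; then Me3SiCl, −78 °C to rt; distil
Reagents that add atoms: chlorotrimethylsilane, C[Si](C)(C)Cl
Why: Kinetic (Ireland-type) deprotonation of the thioester gives the enolate with methyl trans to O–Li, and O-silylation traps it as the (Z)-silyl ketene acetal.

Step 2
Reactants: 3 (Z)-1-(ethylsulfanyl)-1-[(trimethylsilyl)oxy]prop-1-ene; 4 methyl pyruvate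
Product: 6 methyl (2S,3S)-4-(ethylsulfanyl)-2-hydroxy-2,3-dimethyl-4-oxobutanoate, via silyl ether 5 (not isolated)
Conditions: Cu(OTf)2 (10 mol%), (S,S)-t-Bu-box (11 mol%), THF, −78 °C; then 1 M HCl
Reagents that add atoms: none
Why: In this copper–bis(oxazoline)-catalysed Mukaiyama aldol the pyruvate chelates the Lewis acid through both carbonyls, the tert-butyl groups leave the si face of the ketone open to give the (S)-tertiary carbinol (target C3), and the open transition state gives the syn Me/OH pair (target C4).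

Step 3
Reactants: 6 methyl (2S,3S)-4-(ethylsulfanyl)-2-hydroxy-2,3-dimethyl-4-oxobutanoate
Product: 7 methyl (2S,3S)-2-hydroxy-2,3-dimethyl-4-oxobutanoate
Conditions: Et3SiH, 10% Pd/C, CH2Cl2, rt; used crude
Reagents that add atoms: none
Why: The Fukuyama reduction converts only the thioester to the aldehyde under neutral conditions, so the ester, the tertiary alcohol and the α-stereocentre are untouched.

Step 4
Reactants: 7 methyl (2S,3S)-2-hydroxy-2,3-dimethyl-4-oxobutanoate
Product: 9 (3S,4R)-3-hydroxy-3,4-dimethyloxolan-2-one, via diol ester 8 (not isolated)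
Conditions: NaBH4, MeOH, −20 °C; then TsOH·H2O (cat.), CH2Cl2, rt
Reagents that add atoms: none
Why: Borohydride reduces the aldehyde far faster than the α-hydroxy ester, and the resulting γ-hydroxy ester lactonises under acid catalysis without touching either stereocentre.

Step 5
Reactants: 9 (3S,4R)-3-hydroxy-3,4-dimethyloxolan-2-one
Product: 10 (2S,3R)-2,4-dihydroxy-N-methoxy-N,2,3-trimethylbutanamide
Conditions: MeNH(OMe)·HCl (3 equiv), Me3Al (3 equiv), CH2Cl2, 0 °C; then 9, 0 °C to rt; aq. Rochelle salt; used crude at once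
Reagents that add atoms: N,O-dimethylhydroxylamine hydrochloride, CNOC.Cl
Why: Weinreb aminolysis with the chloro(methyl)aluminium amide opens the lactone at the acyl carbon only, so neither stereocentre is touched; the non-acidic work-up and immediate use prevent relactonisation.

Step 6
Reactants: 10 (2S,3R)-2,4-dihydroxy-N-methoxy-N,2,3-trimethylbutanamide
Product: 11 (2S,3R)-4-[(tert-butyldimethylsilyl)oxy]-2-hydroxy-N-methoxy-N,2,3-trimethylbutanamide
Conditions: TBSCl, imidazole, DMF, 0 °C
Reagents that add atoms: tert-butyldimethylsilyl chloride, CC(C)(C)[Si](C)(C)Cl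
Why: Selective silylation of the primary hydroxyl (the tertiary one is inert) stops the hydroxy amide from closing back to lactone 9 and leaves the α-hydroxyl free for the later chelation.

Step 7
Reactants: 12 4-bromo-2-methoxyphenol
Product: 13 1-(benzyloxy)-4-bromo-2-methoxybenzene
Conditions: BnBr, K2CO3, DMF, rt
Reagents that add atoms: benzyl bromide, BrCc1ccccc1
Why: Williamson ether synthesis on the phenoxide gives a phenol protecting group that survives organometallic, hydride, oxidation and Lewis acid steps.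

Step 8
Reactants: 11 (2S,3R)-4-[(tert-butyldimethylsilyl)oxy]-2-hydroxy-N-methoxy-N,2,3-trimethylbutanamide; 13 1-(benzyloxy)-4-bromo-2-methoxybenzene
Product: 15 (2S,3R)-1-[4-(benzyloxy)-3-methoxyphenyl]-4-[(tert-butyldimethylsilyl)oxy]-2-hydroxy-2,3-dimethylbutan-1-one, via arylmagnesium bromide 14 (not isolated)
Conditions: 13 (3.2 equiv), Mg turnings, I2 (cat.), THF, 40 °C; then 11, 0 °C to rt; aq. NH4Cl
Reagents that add atoms: none
Why: In this Weinreb ketone synthesis one equivalent of the Grignard reagent deprotonates the tertiary alcohol and a second adds to the amide, whose magnesium-chelated tetrahedral intermediate survives until the quench, so the ketone forms only on work-up and cannot be attacked twice.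

Step 9
Reactants: 15 (2S,3R)-1-[4-(benzyloxy)-3-methoxyphenyl]-4-[(tert-butyldimethylsilyl)oxy]-2-hydroxy-2,3-dimethylbutan-1-one
Product: 16 (1R,2S,3R)-1-[4-(benzyloxy)-3-methoxyphenyl]-4-[(tert-butyldimethylsilyl)oxy]-2,3-dimethylbutane-1,2-diol
Conditions: Zn(BH4)2, Et2O, −20 to 0 °C; aq. NH4Cl
Reagents that add atoms: none
Why: In this Cram-chelate-controlled reduction zinc bridges the ketone oxygen and the α-hydroxyl, and hydride enters from the methyl side of the five-membered chelate (away from the branched chain) to give the (1R) carbinol (target C2).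

Step 10
Reactants: 16 (1R,2S,3R)-1-[4-(benzyloxy)-3-methoxyphenyl]-4-[(tert-butyldimethylsilyl)oxy]-2,3-dimethylbutane-1,2-diol
Product: 17 (1R,2S,3R)-1-[4-(benzyloxy)-3-methoxyphenyl]-2,3-dimethylbutane-1,2,4-triol
Conditions: Bu4NF, THF, 0 °C to rt
Reagents that add atoms: none
Why: Fluoride-mediated desilylation frees the primary alcohol under non-acidic conditions that cannot ionise the electron-rich benzylic carbinol.

Step 11
Reactants: 17 (1R,2S,3R)-1-[4-(benzyloxy)-3-methoxyphenyl]-2,3-dimethylbutane-1,2,4-triol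
Product: 19 (3S,4S,5R)-5-[4-(benzyloxy)-3-methoxyphenyl]-4-hydroxy-3,4-dimethyloxolan-2-one, via lactol 18 (not isolated)
Conditions: TEMPO (0.2 equiv), PhI(OAc)2 (2.5 equiv), CH2Cl2, rt
Reagents that add atoms: none
Why: In this oxoammonium-mediated oxidative lactonisation the unhindered primary alcohol is oxidised in preference to the neopentyl-type benzylic one, the aldehyde is trapped by the benzylic hydroxyl as a five-membered lactol, and the lactol is oxidised on to the lactone.

Step 12
Reactants: 19 (3S,4S,5R)-5-[4-(benzyloxy)-3-methoxyphenyl]-4-hydroxy-3,4-dimethyloxolan-2-one; 13 1-(benzyloxy)-4-bromo-2-methoxybenzene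
Product: 21 (3S,4S,5R)-2,5-bis[4-(benzyloxy)-3-methoxyphenyl]-3,4-dimethyloxolane-2,4-diol, via aryllithium 20 (not isolated)
Conditions: 13 (2.5 equiv), n-BuLi (2.4 equiv), THF, −78 °C; then 19, −78 °C; aq. NH4Cl at −78 °C; used at once
Reagents that add atoms: none
Why: After bromine–lithium exchange, single addition of the aryllithium to the hindered γ-lactone at −78 °C gives the cyclic hemiketal (mixture at C2 of the oxolane), and the cold, neutral quench avoids retro-aldol and α-epimerisation of the ring-opened hydroxy ketone.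

Step 13
Reactants: 21 (3S,4S,5R)-2,5-bis[4-(benzyloxy)-3-methoxyphenyl]-3,4-dimethyloxolane-2,4-diol
Product: 23 (2R,3S,4R,5R)-2,5-bis[4-(benzyloxy)-3-methoxyphenyl]-3,4-dimethyloxolan-3-ol, via oxocarbenium ion 22 (not isolated)
Conditions: Et3SiH (5 equiv), BF3·OEt2 (2 equiv), CH2Cl2, −78 °C; Et3N then aq. NaHCO3 at −78 °C
Reagents that add atoms: none
Why: In this ionic hydrogenation of the cyclic hemiketal the silane attacks the oxocarbenium ion anti to the adjacent C4 methyl, on the face that carries only the C3 hydroxyl and is remote from the C2 aryl and C3 methyl, so the new C5–H is cis to OH and the ring is all-cis (5R).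

Step 14
Reactants: 23 (2R,3S,4R,5R)-2,5-bis[4-(benzyloxy)-3-methoxyphenyl]-3,4-dimethyloxolan-3-ol
Product: 24 (2R,3S,4R,5R)-2,5-bis(4-hydroxy-3-methoxyphenyl)-3,4-dimethyloxolan-3-ol
Conditions: H2 (1 atm), 10% Pd/C, EtOAc, rt; stop at full conversion
Reagents that add atoms: none
Why: Hydrogenolysis cleaves the two aryl benzyl ethers much faster than the ring benzylic C–O bonds, and the neutral conditions avoid epimerisation of the free-phenol product.

**Compound list**
1 | S-ethyl propanethioate | CCC(=O)SCC | starting material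
2 | lithium (Z)-1-(ethylsulfanyl)prop-1-en-1-olate | C/C=C(/O[Li])SCC | intermediate
3 | (Z)-1-(ethylsulfanyl)-1-[(trimethylsilyl)oxy]prop-1-ene | C/C=C(/O[Si](C)(C)C)SCC | intermediate
4 | methyl pyruvate (methyl 2-oxopropanoate) | CC(=O)C(=O)OC | starting material
5 | methyl (2S,3S)-4-(ethylsulfanyl)-2,3-dimethyl-4-oxo-2-[(trimethylsilyl)oxy]butanoate | CCSC(=O)[C@@H](C)[C@](C)(O[Si](C)(C)C)C(=O)OC | intermediate
6 | methyl (2S,3S)-4-(ethylsulfanyl)-2-hydroxy-2,3-dimethyl-4-oxobutanoate | CCSC(=O)[C@@H](C)[C@](C)(O)C(=O)OC | intermediate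
7 | methyl (2S,3S)-2-hydroxy-2,3-dimethyl-4-oxobutanoate | O=C[C@@H](C)[C@](C)(O)C(=O)OC | intermediate
8 | methyl (2S,3R)-2,4-dihydroxy-2,3-dimethylbutanoate | OC[C@@H](C)[C@](C)(O)C(=O)OC | intermediate
9 | (3S,4R)-3-hydroxy-3,4-dimethyloxolan-2-one (methyls cis) | O=C1OC[C@@H](C)[C@]1(C)O | intermediate
10 | (2S,3R)-2,4-dihydroxy-N-methoxy-N,2,3-trimethylbutanamide | OC[C@@H](C)[C@](C)(O)C(=O)N(C)OC | intermediate
11 | (2S,3R)-4-[(tert-butyldimethylsilyl)oxy]-2-hydroxy-N-methoxy-N,2,3-trimethylbutanamide | CC(C)(C)[Si](C)(C)OC[C@@H](C)[C@](C)(O)C(=O)N(C)OC | intermediate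
12 | 4-bromo-2-methoxyphenol | COc1cc(Br)ccc1O | starting material
13 | 1-(benzyloxy)-4-bromo-2-methoxybenzene | COc1cc(Br)ccc1OCc1ccccc1 | intermediate
14 | [4-(benzyloxy)-3-methoxyphenyl]magnesium bromide | Br[Mg]c1ccc(OCc2ccccc2)c(OC)c1 | intermediate
15 | (2S,3R)-1-[4-(benzyloxy)-3-methoxyphenyl]-4-[(tert-butyldimethylsilyl)oxy]-2-hydroxy-2,3-dimethylbutan-1-one | CC(C)(C)[Si](C)(C)OC[C@@H](C)[C@](C)(O)C(=O)c1ccc(OCc2ccccc2)c(OC)c1 | intermediate
16 | (1R,2S,3R)-1-[4-(benzyloxy)-3-methoxyphenyl]-4-[(tert-butyldimethylsilyl)oxy]-2,3-dimethylbutane-1,2-diol | CC(C)(C)[Si](C)(C)OC[C@@H](C)[C@](C)(O)[C@H](O)c1ccc(OCc2ccccc2)c(OC)c1 | intermediate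
17 | (1R,2S,3R)-1-[4-(benzyloxy)-3-methoxyphenyl]-2,3-dimethylbutane-1,2,4-triol | OC[C@@H](C)[C@](C)(O)[C@H](O)c1ccc(OCc2ccccc2)c(OC)c1 | intermediate
18 | (3S,4S,5R)-5-[4-(benzyloxy)-3-methoxyphenyl]-3,4-dimethyloxolane-2,4-diol (lactol, both anomers) | OC1O[C@H](c2ccc(OCc3ccccc3)c(OC)c2)[C@@](C)(O)[C@@H]1C | intermediate
19 | (3S,4S,5R)-5-[4-(benzyloxy)-3-methoxyphenyl]-4-hydroxy-3,4-dimethyloxolan-2-one (aryl and both methyls cis) | O=C1O[C@H](c2ccc(OCc3ccccc3)c(OC)c2)[C@@](C)(O)[C@@H]1C | intermediate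
20 | [4-(benzyloxy)-3-methoxyphenyl]lithium | [Li]c1ccc(OCc2ccccc2)c(OC)c1 | intermediate
21 | (3S,4S,5R)-2,5-bis[4-(benzyloxy)-3-methoxyphenyl]-3,4-dimethyloxolane-2,4-diol (hemiketal, mixture at C2) | OC1(c2ccc(OCc3ccccc3)c(OC)c2)O[C@H](c2ccc(OCc3ccccc3)c(OC)c2)[C@@](C)(O)[C@@H]1C | intermediate
22 | (2R,3S,4S)-2,5-bis[4-(benzyloxy)-3-methoxyphenyl]-3-hydroxy-3,4-dimethyl-3,4-dihydro-2H-furan-1-ium (oxocarbenium ion) | COc1cc(C2=[O+][C@H](c3ccc(OCc4ccccc4)c(OC)c3)[C@@](C)(O)[C@@H]2C)ccc1OCc1ccccc1 | intermediate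
23 | (2R,3S,4R,5R)-2,5-bis[4-(benzyloxy)-3-methoxyphenyl]-3,4-dimethyloxolan-3-ol | COc1cc([C@H]2O[C@@H](c3ccc(OCc4ccccc4)c(OC)c3)[C@@H](C)[C@]2(C)O)ccc1OCc1ccccc1 | intermediate
24 | (2R,3S,4R,5R)-2,5-bis(4-hydroxy-3-methoxyphenyl)-3,4-dimethyloxolan-3-ol | COc1cc([C@H]2O[C@@H](c3ccc(O)c(OC)c3)[C@@H](C)[C@]2(C)O)ccc1O | target

**Step count and risks**
Total steps: 14. Longest linear sequence: 13 steps (1 to 24 through steps 1–6 and 8–14); step 7 is a one-step branch whose product 13 is used twice.

Steps most likely to fail: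

- Step 9 (the chelate must distinguish methyl from the branched chain at a quaternary centre, so the diastereomer ratio at C2 may be modest). The fallback reverses the order of bond formation at C2: the aryl group is added to an aldehyde under Felkin–Anh control instead of hydride to the aryl ketone. It sets out from lactone 9. Silylation of the tertiary alcohol (TBSOTf, 2,6-lutidine, CH2Cl2) gives (3S,4R)-3-[(tert-butyldimethylsilyl)oxy]-3,4-dimethyloxolan-2-one F1. Half-reduction ((i-Bu)2AlH, CH2Cl2, −78 °C) gives the lactol (3S,4R)-3-[(tert-butyldimethylsilyl)oxy]-3,4-dimethyloxolan-2-ol F2. Aryllithium 20 (made from 13 and n-BuLi as in step 12; 2.5 equiv, THF, −78 to 0 °C) then adds to its open hydroxy-aldehyde form anti to the bulky, non-chelating α-silyloxy group and past the methyl group, giving (1R,2S,3R)-1-[4-(benzyloxy)-3-methoxyphenyl]-2-[(tert-butyldimethylsilyl)oxy]-2,3-dimethylbutane-1,4-diol F3. Bu4NF removes the silyl group and the route is rejoined at triol 17.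

- Step 11 (the benzylic secondary alcohol or the vicinal diol may be oxidised or cleaved before the primary alcohol has closed to the lactol). The fallback never takes the future C5 carbon below the acid oxidation level: the key aldol is run on an aryl 1,2-diketone in place of methyl pyruvate. It sets out from 3 and from arylmagnesium bromide 14 (made from 13 and Mg as in step 8). Acylation of 14 with N-methoxy-N-methylpropanamide gives 1-[4-(benzyloxy)-3-methoxyphenyl]propan-1-one F4, and SeO2 (dioxane–H2O, reflux) oxidises it to 1-[4-(benzyloxy)-3-methoxyphenyl]propane-1,2-dione F5. The same Cu(OTf)2/(S,S)-t-Bu-box aldol with 3 (attack at the acetyl carbonyl of the chelated diketone, HCl work-up) gives S-ethyl (2S,3S)-4-[4-(benzyloxy)-3-methoxyphenyl]-3-hydroxy-2,3-dimethyl-4-oxobutanethioate F6. Zn(BH4)2 reduction as in step 9 gives S-ethyl (2S,3S,4R)-4-[4-(benzyloxy)-3-methoxyphenyl]-3,4-dihydroxy-2,3-dimethylbutanethioate F7, whose benzylic hydroxyl displaces the thiol on treatment with Et3N/DMAP in CH2Cl2, returning to lactone 19.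

- Step 13 (acid can open the strained all-cis ring at either electron-rich benzylic position, giving epimers or over-reduction, and the facial selectivity rests on sterics). The fallback sets C4 and C5 by a hydroxyl-directed hydrogenation instead of an ionic reduction. It sets out from hemiketal 21. Dehydration under basic conditions (MsCl, Et3N, CH2Cl2, −20 °C) gives (2R,3S)-2,5-bis[4-(benzyloxy)-3-methoxyphenyl]-3,4-dimethyl-2,3-dihydrofuran-3-ol F8. H2 with [Ir(cod)(PCy3)(py)]PF6 in CH2Cl2, anchored by the tertiary hydroxyl, then delivers both hydrogens to the face that carries OH (also the face remote from the C2 aryl and C3 methyl), returning to 23.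

**Further compounds**
F1 | step 9 | (3S,4R)-3-[(tert-butyldimethylsilyl)oxy]-3,4-dimethyloxolan-2-one | O=C1OC[C@@H](C)[C@]1(C)O[Si](C)(C)C(C)(C)C
F2 | step 9 | (3S,4R)-3-[(tert-butyldimethylsilyl)oxy]-3,4-dimethyloxolan-2-ol | OC1OC[C@@H](C)[C@]1(C)O[Si](C)(C)C(C)(C)C
F3 | step 9 | (1R,2S,3R)-1-[4-(benzyloxy)-3-methoxyphenyl]-2-[(tert-butyldimethylsilyl)oxy]-2,3-dimethylbutane-1,4-diol | OC[C@@H](C)[C@](C)(O[Si](C)(C)C(C)(C)C)[C@H](O)c1ccc(OCc2ccccc2)c(OC)c1
F4 | step 11 | 1-[4-(benzyloxy)-3-methoxyphenyl]propan-1-one | CCC(=O)c1ccc(OCc2ccccc2)c(OC)c1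
F5 | step 11 | 1-[4-(benzyloxy)-3-methoxyphenyl]propane-1,2-dione | CC(=O)C(=O)c1ccc(OCc2ccccc2)c(OC)c1
F6 | step 11 | S-ethyl (2S,3S)-4-[4-(benzyloxy)-3-methoxyphenyl]-3-hydroxy-2,3-dimethyl-4-oxobutanethioate | CCSC(=O)[C@@H](C)[C@](C)(O)C(=O)c1ccc(OCc2ccccc2)c(OC)c1
F7 | step 11 | S-ethyl (2S,3S,4R)-4-[4-(benzyloxy)-3-methoxyphenyl]-3,4-dihydroxy-2,3-dimethylbutanethioate | CCSC(=O)[C@@H](C)[C@](C)(O)[C@H](O)c1ccc(OCc2ccccc2)c(OC)c1
F8 | step 13 | (2R,3S)-2,5-bis[4-(benzyloxy)-3-methoxyphenyl]-3,4-dimethyl-2,3-dihydrofuran-3-ol | COc1cc(C2=C(C)[C@](C)(O)[C@@H](c3ccc(OCc4ccccc4)c(OC)c3)O2)ccc1OCc1ccccc1
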